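**Plan**

- Ret­rosynthesis: remove the eleven O-benzyl groups; take both fisetinidol units back from C3–OH/C4–H to C3=C4 alkenes; cut the two ring-C bonds O1–C2; finally cut the two bonds from catechin C6 and C8 to the future C4 carbons.
- Enabling feature: in each fisetinidol unit O1–C2 links the ring-A resorcinol oxygen to the benzylic C2. With C3=C4 in place, C2–C3–C4 is an allyl unit with ring B on C2 and ring A plus the catechin ring on C4, so C2 is the open end of a 1,1,3-triarylallyl cation.
- Forward: (+)-catechin is perbenzylated and 6,8-dibrominated; its dimetallated form adds twice to the carbonyl of a silyl-protected 2'-hydroxychalcone; fluoride frees the two phenols; one chiral-acid step closes both pyran rings; hydroboration–oxidation and hydrogenolysis finish.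
- Stereochemistry: catechin C2/C3 come from the chiral pool; both fisetinidol C2 centres are set by the chiral phosphoramide counter-anion during ring closure; C3 and C4 of each unit follow from syn hydroboration on the face opposite the C2 aryl group.

Key step: step 8

Remark: which antipode of the phosphoramide gives the required sense cannot be derived on paper; it would be chosen by trial in a model closure.
Remark: the chromene C2 descriptor is S and becomes R after hydroboration only because the CIP rank of C3 changes; the spatial arrangement is the one of the target.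
Remark: the benzylated acetophenone and benzaldehyde are taken as purchased catalogue chemicals.

**Route**

Step 1
Reactants: 1 (+)-catechin
Product: 2 tetra-O-benzylcatechin (phenols benzylated; C3–OH free)
Conditions: BnBr (4.4 equiv), K2CO3, DMF, 0 °C to rt
Reagents that add atoms: benzyl bromide, BrCc1ccccc1
Why: Williamson ether synthesis on the four phenoxides: K2CO3 is strong enough for the phenols but not for the C3 alcohol, so only the aryl oxygens should be benzylated and the two stereocentres are not touched.

Step 2
Reactants: 2 tetra-O-benzylcatechin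
Product: 3 penta-O-benzylcatechin
Conditions: NaH, BnBr, DMF, 0 °C to rt
Reagents that add atoms: benzyl bromide, BrCc1ccccc1
Why: Williamson ether synthesis on the secondary alkoxide made with NaH; because every phenol is already capped, no quinone methide can open ring C and C2 cannot epimerise.

Step 3
Reactants: 3 penta-O-benzylcatechin
Product: 4 6,8-dibromo-penta-O-benzylcatechin
Conditions: NBS (2.1 equiv), CH2Cl2, 0 °C to rt
Reagents that add atoms: N-bromosuccinimide, O=C1CCC(=O)N1Br
Why: Electrophilic aromatic bromination: ring A with its three oxygen substituents is far more nucleophilic than ring B or the benzyl rings and its only free positions are C6 and C8, so two equivalents of NBS should give the 6,8-dibromide.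

Step 4
Reactants: 5 1-[4-(benzyloxy)-2-hydroxyphenyl]ethanone; 6 3,4-bis(benzyloxy)benzaldehyde
Product: 7 (E)-2'-hydroxy-4'-benzyloxy-3,4-dibenzyloxychalcone
Conditions: KOH, EtOH, rt; dilute HCl work-up
Reagents that add atoms: none
Why: Claisen–Schmidt condensation (crossed aldol addition of the methyl ketone enolate to a non-enolisable aldehyde followed by E1cB loss of water) gives the (E)-enone, and under strong base the 2'-phenoxide holds the open chalcone in preference to the flavanone.

Step 5
Reactants: 7 (E)-2'-hydroxychalcone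
Product: 8 (E)-2'-(triisopropylsilyloxy)chalcone
Conditions: TIPSOTf (1.3 equiv), 2,6-lutidine, CH2Cl2, 0 °C to rt
Reagents that add atoms: triisopropylsilyl trifluoromethanesulfonate, CC(C)[Si](C(C)C)(C(C)C)OS(=O)(=O)C(F)(F)F
Why: O-Silylation of the hydrogen-bonded 2'-phenol by the silyl triflate in the presence of a hindered pyridine; the triisopropylsilyl group is chosen because its bulk should hold back oxygen-to-oxygen silyl transfer to the tertiary alkoxide of step 6 and because fluoride removes it without acid.

Step 6
Reactants: 4 6,8-dibromo-penta-O-benzylcatechin; 8 (E)-2'-(triisopropylsilyloxy)chalcone (2.4 equiv)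
Product: 11 bis(silyl ether) bis-carbinol (mixture of carbinol epimers), via dilithiated catechin ether 9 (not isolated), via diceriated catechin ether 10 (not isolated)
Conditions: t-BuLi (4.2 equiv), THF, −78 °C; anhydrous CeCl3 (2.3 equiv), −78 °C; then 8, −78 to −40 °C; H2O quench at −40 °C
Reagents that add atoms: none
Why: Bromine–lithium exchange at both positions (two equivalents of t-BuLi per bromine, the second consuming the tert-butyl bromide formed), transmetalation to the oxophilic and weakly basic aryl cerium dichloride, and organocerium 1,2-addition to the non-enolisable enone carbonyl in preference to conjugate addition; the two new carbinol centres form without control, which does no harm because both are erased by ionisation in step 8.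

Step 7
Reactants: 11 bis(silyl ether) bis-carbinol
Product: 12 bis-phenol bis-carbinol (mixture of carbinol epimers; key-step precursor)
Conditions: Bu4NF (2.2 equiv), THF, −20 to 0 °C; ice-cold pH 7 aqueous work-up; used at once without chromatography
Reagents that add atoms: none
Why: Fluoride-induced cleavage of the two aryl silyl ethers, driven by Si–F bond formation, under basic conditions in which the tertiary allylic alcohols cannot ionise; cold neutral work-up and immediate use are meant to keep the very acid-sensitive ortho-hydroxyaryl carbinols from closing without the chiral acid.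

Step 8
Reactants: 12 bis-phenol bis-carbinol
Product: 13 bis[(2S)-2H-chromen-4-yl] penta-O-benzylcatechin
Conditions: H8-BINOL-derived N-triflylphosphoramide bearing 3,3'-bis(2,4,6-triisopropylphenyl) groups (10 mol %, antipode that gives the drawn configuration at both new C2 centres), toluene (0.01 M), −78 °C; Et3N added at −78 °C
Reagents that add atoms: none
Why: The chiral N-triflylphosphoramide protonates each tertiary, doubly benzylic allylic hydroxyl and water leaves in an SN1-type ionisation, giving a 1,1,3-triarylallyl cation held as a hydrogen-bonded contact ion pair with the chiral phosphoramide anion, so that every carbinol epimer converges on the same intermediate. The closest known reaction type is the chiral Brønsted acid-catalysed intramolecular allylic substitution of ortho-hydroxyaryl allylic alcohols to 2,4-diaryl-2H-chromenes. Each of the two pyran rings closes when the resorcinol-ring hydroxyl attacks the allyl terminus that carries the 3,4-dibenzyloxyphenyl group, a 6-endo-trig closure (equivalently an oxa-6π closure of the vinylogous ortho-quinone methide), attack at the other terminus being excluded because it would give a four-membered ring. Each of the two new C2 stereocentres is set by the chiral counter-anion, which binds the phenol O–H and covers one face of the cation terminus, while the catechin stereocentres are too remote to bias either closure. The step needs enantiofacial selectivity at both termini and O- over C-attack: the first is secured by tight ion pairing in toluene at low temperature with ionisation made dependent on the chiral acid, the second by the substrate, since the catechin ring has no free ortho position and the one free ortho carbon of the resorcinol ring is meta to both of its oxygens.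

Step 9
Reactants: 13 bis[(2S)-2H-chromen-4-yl] penta-O-benzylcatechin
Product: 15 undeca-O-benzyl triflavanoid with two free C3 hydroxyls, via bis(C3-borane) 14 (not isolated)
Conditions: BH3·THF (6 equiv), THF, 0 °C to rt; then aq NaOH, 30% H2O2, 0 °C to rt
Reagents that add atoms: hydrogen peroxide, OO
Why: Hydroboration–oxidation: borane adds syn across each C3=C4 bond with boron on C3, away from the diaryl-substituted C4, and from the face opposite the C2 aryl group (as known for flav-3-enes and for cycloalkenes that carry a 2,6-dialkoxyphenyl group), and oxidation with retention then puts the C3 hydroxyl trans to the C2 aryl group and the C4 hydrogen cis to that hydroxyl, which is the 2,3-trans-3,4-trans (2R,3S,4S) pattern of both fisetinidol units.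

Step 10
Reactants: 15 undeca-O-benzyl triflavanoid
Product: 16 target, fisetinidol-(4α→8)-catechin-(6→4α)-fisetinidol
Conditions: H2 (1 atm), Pd(OH)2 on carbon, THF/MeOH/H2O, rt
Reagents that add atoms: none
Why: Hydrogenolysis of all eleven benzyl ethers over Pd(OH)2 on carbon under neutral conditions, in which the benzylic O1–C2 ring bonds and the C4–aryl bonds of flavan-3-ol oligomers are known to hold, so that no stereocentre is touched.

**Compound list**

1 | (+)-catechin, (2R,3S)-2-(3,4-dihydroxyphenyl)chromane-3,5,7-triol | Oc1cc(O)c2c(c1)O[C@H](c1ccc(O)c(O)c1)[C@@H](O)C2 | starting material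

2 | (2R,3S)-5,7-bis(benzyloxy)-2-[3,4-bis(benzyloxy)phenyl]chroman-3-ol | O(Cc9ccccc9)c1cc(OCc9ccccc9)c2c(c1)O[C@H](c1ccc(OCc9ccccc9)c(OCc9ccccc9)c1)[C@@H](O)C2 | intermediate

3 | (2R,3S)-3,5,7-tris(benzyloxy)-2-[3,4-bis(benzyloxy)phenyl]chromane | O(Cc9ccccc9)c1cc(OCc9ccccc9)c2c(c1)O[C@H](c1ccc(OCc9ccccc9)c(OCc9ccccc9)c1)[C@@H](OCc9ccccc9)C2 | intermediate

4 | (2R,3S)-3,5,7-tris(benzyloxy)-2-[3,4-bis(benzyloxy)phenyl]-6,8-dibromochromane | O(Cc9ccccc9)c1c(Br)c(OCc9ccccc9)c2c(c1Br)O[C@H](c1ccc(OCc9ccccc9)c(OCc9ccccc9)c1)[C@@H](OCc9ccccc9)C2 | intermediate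

5 | 1-[4-(benzyloxy)-2-hydroxyphenyl]ethanone | CC(=O)c1ccc(OCc9ccccc9)cc1O | starting material

6 | 3,4-bis(benzyloxy)benzaldehyde | O=Cc1ccc(OCc9ccccc9)c(OCc9ccccc9)c1 | starting material

7 | (E)-1-[4-(benzyloxy)-2-hydroxyphenyl]-3-[3,4-bis(benzyloxy)phenyl]prop-2-en-1-one | O=C(/C=C/c1ccc(OCc9ccccc9)c(OCc9ccccc9)c1)c1ccc(OCc9ccccc9)cc1O | intermediate

8 | (E)-1-{4-(benzyloxy)-2-[(triisopropylsilyl)oxy]phenyl}-3-[3,4-bis(benzyloxy)phenyl]prop-2-en-1-one | O=C(/C=C/c1ccc(OCc9ccccc9)c(OCc9ccccc9)c1)c1ccc(OCc9ccccc9)cc1O[Si](C(C)C)(C(C)C)C(C)C | intermediate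

9 | 6,8-dilithio derivative of penta-O-benzylcatechin | [Li]c1c(OCc9ccccc9)c2c(c([Li])c1OCc9ccccc9)O[C@H](c1ccc(OCc9ccccc9)c(OCc9ccccc9)c1)[C@@H](OCc9ccccc9)C2 | intermediate (not isolated)

10 | 6,8-bis(dichlorocerio) derivative of penta-O-benzylcatechin (trivalent cerium) | Cl[Ce](Cl)c1c(OCc9ccccc9)c2c(c([Ce](Cl)Cl)c1OCc9ccccc9)O[C@H](c1ccc(OCc9ccccc9)c(OCc9ccccc9)c1)[C@@H](OCc9ccccc9)C2 | intermediate (not isolated)

11 | (2R,3S)-3,5,7-tris(benzyloxy)-2-[3,4-bis(benzyloxy)phenyl]-6,8-bis{(2E)-1-{4-(benzyloxy)-2-[(triisopropylsilyl)oxy]phenyl}-3-[3,4-bis(benzyloxy)phenyl]-1-hydroxyprop-2-en-1-yl}chromane, carbinol epimers | OC(/C=C/c1ccc(OCc9ccccc9)c(OCc9ccccc9)c1)(c1ccc(OCc9ccccc9)cc1O[Si](C(C)C)(C(C)C)C(C)C)c1c(OCc9ccccc9)c2c(c(C(O)(/C=C/c3ccc(OCc9ccccc9)c(OCc9ccccc9)c3)c3ccc(OCc9ccccc9)cc3O[Si](C(C)C)(C(C)C)C(C)C)c1OCc9ccccc9)O[C@H](c1ccc(OCc9ccccc9)c(OCc9ccccc9)c1)[C@@H](OCc9ccccc9)C2 | intermediate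

12 | (2R,3S)-3,5,7-tris(benzyloxy)-2-[3,4-bis(benzyloxy)phenyl]-6,8-bis{(2E)-1-[4-(benzyloxy)-2-hydroxyphenyl]-3-[3,4-bis(benzyloxy)phenyl]-1-hydroxyprop-2-en-1-yl}chromane, carbinol epimers | OC(/C=C/c1ccc(OCc9ccccc9)c(OCc9ccccc9)c1)(c1ccc(OCc9ccccc9)cc1O)c1c(OCc9ccccc9)c2c(c(C(O)(/C=C/c3ccc(OCc9ccccc9)c(OCc9ccccc9)c3)c3ccc(OCc9ccccc9)cc3O)c1OCc9ccccc9)O[C@H](c1ccc(OCc9ccccc9)c(OCc9ccccc9)c1)[C@@H](OCc9ccccc9)C2 | intermediate

13 | (2R,3S)-3,5,7-tris(benzyloxy)-2-[3,4-bis(benzyloxy)phenyl]-6,8-bis{(2S)-7-(benzyloxy)-2-[3,4-bis(benzyloxy)phenyl]-2H-chromen-4-yl}chromane | O(Cc9ccccc9)c1ccc2c(c1)O[C@H](c1ccc(OCc9ccccc9)c(OCc9ccccc9)c1)C=C2c1c(OCc9ccccc9)c2c(c(C3=C[C@@H](c4ccc(OCc9ccccc9)c(OCc9ccccc9)c4)Oc4cc(OCc9ccccc9)ccc34)c1OCc9ccccc9)O[C@H](c1ccc(OCc9ccccc9)c(OCc9ccccc9)c1)[C@@H](OCc9ccccc9)C2 | intermediate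

14 | bis(C3-dihydroboryl) adduct of 13, boron on C3 of each fisetinidol ring in the place and on the face later taken by the hydroxyl of 15 | O(Cc9ccccc9)c1ccc2c(c1)O[C@H](c1ccc(OCc9ccccc9)c(OCc9ccccc9)c1)[C@@H](B)[C@@H]2c1c(OCc9ccccc9)c2c(c([C@@H]3c4ccc(OCc9ccccc9)cc4O[C@H](c4ccc(OCc9ccccc9)c(OCc9ccccc9)c4)[C@H]3B)c1OCc9ccccc9)O[C@H](c1ccc(OCc9ccccc9)c(OCc9ccccc9)c1)[C@@H](OCc9ccccc9)C2 | intermediate (not isolated)

15 | (2R,3S)-3,5,7-tris(benzyloxy)-2-[3,4-bis(benzyloxy)phenyl]-6,8-bis{(2R,3S,4S)-7-(benzyloxy)-2-[3,4-bis(benzyloxy)phenyl]-3-hydroxy-3,4-dihydro-2H-chromen-4-yl}chromane | O(Cc9ccccc9)c1ccc2c(c1)O[C@H](c1ccc(OCc9ccccc9)c(OCc9ccccc9)c1)[C@@H](O)[C@@H]2c1c(OCc9ccccc9)c2c(c([C@@H]3c4ccc(OCc9ccccc9)cc4O[C@H](c4ccc(OCc9ccccc9)c(OCc9ccccc9)c4)[C@H]3O)c1OCc9ccccc9)O[C@H](c1ccc(OCc9ccccc9)c(OCc9ccccc9)c1)[C@@H](OCc9ccccc9)C2 | intermediate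

16 | (2R,3S)-2-(3,4-dihydroxyphenyl)-6,8-bis[(2R,3S,4S)-2-(3,4-dihydroxyphenyl)-3,7-dihydroxy-3,4-dihydro-2H-chromen-4-yl]chromane-3,5,7-triol | Oc1ccc2c(c1)O[C@H](c1ccc(O)c(O)c1)[C@@H](O)[C@@H]2c1c(O)c2c(c([C@@H]3c4ccc(O)cc4O[C@H](c4ccc(O)c(O)c4)[C@H]3O)c1O)O[C@H](c1ccc(O)c(O)c1)[C@@H](O)C2 | target

**Count and risks**

Total step count: 10. Longest linear sequence: 8 steps from (+)-catechin (steps 1, 2, 3, 6, 7, 8, 9, 10).

Steps most likely to fail:

Step 8. What may go wrong is ionisation that is not tied to the chiral acid: a loose ion pair of the strongly stabilised cation, or closure through the neutral quinone methide. Either would erode facial selectivity at one or both C2 centres; intermolecular Friedel–Crafts capture of the cation is a further side path. Fallback: setting out from 12, both rings are closed with an achiral acid (diphenyl phosphate, CH2Cl2, −20 °C). This should give the bis-chromene as a mixture of C2 epimers F1, which are diastereomers because the catechin core is a single enantiomer. They are separated by preparative HPLC, and the isomer with both new centres S is 13, where the route is rejoined before step 9. The assignment would be checked after step 9 through the ring-C coupling constants and circular dichroism expected for 2,3-trans-3,4-trans units.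

Step 6. What may go wrong is the second bromine–lithium exchange on the already metallated ring, or the second crowded carbonyl addition, stalling so that only one arm is installed; conjugate addition is a side path. Fallback: setting out from 4, one bromine is exchanged with n-BuLi (1 equiv, THF, −78 °C), and the aryl lithium is transmetallated with CeCl3 and added to 8. This should give the mono-carbinol monobromide F2, drawn with the carbinol at C8; the C6 regioisomer would serve equally well. F2 is isolated, and a second cycle on it (t-BuLi, 3 equiv, the first deprotonating the hydroxyl; CeCl3; 8) installs the other arm and comes back to the route at 11.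

Step 7. What may go wrong is transfer of the silyl group from the phenol oxygen to the neighbouring tertiary oxygen, or closure of the bare phenoxide or phenol to the chromene without the chiral anion during fluoride treatment and work-up. Fallback without any silyl group: setting out from 7, NaH (1 equiv, THF, 0 °C) gives the sodium phenolate of the chalcone F3. This is added at −78 °C to the dicerium reagent 10 made from 4 as in step 6; addition of aryl metals to salts of ortho-hydroxyaryl ketones is classical chemistry. Cold neutral work-up should give 12 directly, so no fluoride step is needed and the route is rejoined at 12 before step 8.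

**Further compounds**

F1 | step 8 | C2-epimer mixture of the bis-chromene 13 (both chromene C2 centres undefined, catechin core 2R,3S) | O(Cc9ccccc9)c1ccc2c(c1)OC(c1ccc(OCc9ccccc9)c(OCc9ccccc9)c1)C=C2c1c(OCc9ccccc9)c2c(c(C3=CC(c4ccc(OCc9ccccc9)c(OCc9ccccc9)c4)Oc4cc(OCc9ccccc9)ccc34)c1OCc9ccccc9)O[C@H](c1ccc(OCc9ccccc9)c(OCc9ccccc9)c1)[C@@H](OCc9ccccc9)C2

F2 | step 6 | (2R,3S)-3,5,7-tris(benzyloxy)-2-[3,4-bis(benzyloxy)phenyl]-6-bromo-8-{(2E)-1-{4-(benzyloxy)-2-[(triisopropylsilyl)oxy]phenyl}-3-[3,4-bis(benzyloxy)phenyl]-1-hydroxyprop-2-en-1-yl}chromane, carbinol epimers | Brc1c(OCc9ccccc9)c2c(c(C(O)(/C=C/c3ccc(OCc9ccccc9)c(OCc9ccccc9)c3)c3ccc(OCc9ccccc9)cc3O[Si](C(C)C)(C(C)C)C(C)C)c1OCc9ccccc9)O[C@H](c1ccc(OCc9ccccc9)c(OCc9ccccc9)c1)[C@@H](OCc9ccccc9)C2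

F3 | step 7 | sodium 5-(benzyloxy)-2-{(E)-3-[3,4-bis(benzyloxy)phenyl]prop-2-enoyl}phenolate | [Na+].[O-]c1cc(OCc9ccccc9)ccc1C(=O)/C=C/c1ccc(OCc9ccccc9)c(OCc9ccccc9)c1
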